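A one-step world has one rate constant and one exponential. These flasks instead put 4 additions in a row on each starting material, each consuming one partner and giving one by-product, while partner may also decompose or go dormant.

| setting | north | north-east | beta | zeta |
|---|---|---|---|---|
| starting material | 0.010 M | 0.010 M | 0.010 M | 0.010 M |
| partner | 1.7 equiv | 8 equiv | 2.50 equiv | 10.0 equiv |
| remark | run made earlier | run made earlier |  |  |
| time |  |  | 6.0 d | 6.0 d |

| run | time / d | tetra adduct / % | starting material / % |
|---|---|---|---|
| north | 0.833 | 0.1 | 76.2 |
| north | 1.67 | 0.3 | 63.0 |
| north | 2.50 | 1.7 | 52.4 |
| north | 3.00 | 1.3 | 46.0 |
| north | 4.00 | 1.2 | 39.5 |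
| north-east | 0.833 | 0.6 | 30.3 |
| north-east | 1.67 | 8.3 | 10.6 |
| north-east | 2.50 | 17.0 | 3.3 |
| north-east | 3.00 | 23.9 | 1.2 |
| north-east | 4.00 | 36.4 | 2.7 |

(each reading ± 1 percentage point)

- the winner by amount of tetra adduct, in percent of the starting material charged; "neither" if no more than 2 percentage points parts them (beta / zeta / neither)
- how much tetra adduct is there at the end, in percent of the starting material charged: beta
- how much tetra adduct is there at the end, in percent of the starting material charged: zeta

- candidate steps: starting material + partner -> first product + by-product; partner + first product -> bis adduct + by-product; partner + bis adduct -> triple product + by-product; partner + triple product -> tetra adduct + by-product; partner -> decomposition product; partner <-> dormant form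

Two chemists disagree. The counter writes the balance of sites: complete conversion takes 4 equiv of partner. Beta, with 2.50 equiv, holds less than that, so partner is the limiting reagent there, short by 0.0150 M, and tetra adduct is capped at 62.5%. Zeta has no such shortfall, so the counter expects its tetra adduct to approach the whole charge.

The clock-watcher replies that a cap is not a yield. In the north-east run, starting material fell to 30.3% by 0.833 d; that pseudo-first-order loss, divided by the partner charged, reads 17.9 /M/d. Yet tetra adduct there read 36.4% at 4.00 d, despite the excess of partner.

My own reckoning joins the two in the surplus dose: the constant read above, times the charged c(partner) less 4 times the charged c(starting material), times the time. The surplus is the partner, free or dormant, left over once each site is filled, so the dose is an estimate in first-step e-foldings, reckoned as if that surplus were free partner. Zeta has a surplus of 0.0600 M and a dose of 6.45, more than the 2.87 of north-east at its last reading. Beta's surplus is negative, so it has no floor. I therefore expect zeta well above 36.4%, an expectation and not the forecast's number.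

The forecast, the clock-watcher's, says zeta, with 3% for beta and 68% for zeta, by “Integrating partner exposure (concentration × time) by hand”.

The simulation gives zeta, with 3.67% for beta and 77.2% for zeta.

    starting material + partner → first product + by-product (k = 1.30 /M/h)
    partner + first product → bis adduct + by-product (k = 0.840 /M/h)
    partner + bis adduct → triple product + by-product (k = 1.30 /M/h)
    partner + triple product → tetra adduct + by-product (k = 0.470 /M/h)
    partner → decomposition product (k = 4.40 × 10⁻⁵ /h)
    partner ⇌ dormant form (K = 0.650, k = 0.250 /h)

Beta lies far below the counter's cap, and zeta stands 9.2 percentage points above the forecast at its dose of 6.45. The counter's view comes true in one further flask. The neighbour like zeta but with 40.0 equiv has a surplus of 0.360 M and a dose of 38.7, more than zeta's. At 6.00 d that neighbour holds >99.9% tetra adduct, with 54% of its partner charge still unbound.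

The numbers in the tables come from a simulation for an exercise, and the scatter is random.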